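**Retrosynthetic overview**
1. Locants: C1 quaternary C–CH3, C2 CH(OH), C3 CH2, C4 C(OH)(iPr), C5 ring-fusion CH, C6 CH(O-angeloyl), C7 CH2, C8 C(CH3)=, C9 =CH, C10 CH(O-angeloyl). Target 22 ← ketone 21 (reduction at C2) ← diol 19 (double angeloylation) ← diene 18 (ring-closing metathesis at C8=C9, closing the seven-membered ring last).
2. 18 ← aldehyde 16 (C6–C7 allylboration) ← aldol 14 (Tamao oxidation, then oxidation at C6) ← enol silane 11 (Mukaiyama aldol, C1–C10) ← cyclopentenone 8 (hydroxyl-directed conjugate addition, C5–C6).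
3. Enabling feature: in the five-membered ring C1–C5, the methylene C3 lies between oxygen-bearing C2 and the tertiary carbinol C4. This is a 4-hydroxycyclopent-2-enone retron (C2=O, C1=C5, C4–OH), the oxa-Piancatelli product of a furan-2-ylmethanol: the furan oxygen becomes the C2 carbonyl oxygen, the CH2OH carbon becomes C3, and the isopropyl-bearing furan carbon becomes C4.
4. Key disconnection C3–C4: dearomative 4π electrocyclisation of the flat, achiral furan 5 under a chiral Brønsted acid. It sets C4, which then controls C5 and C1 directly and, with reagents, C10, C6 and C2. Furan 5 comes in three steps from methyl 3-methylfuran-2-carboxylate.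
5. Ring order: five-membered carbocycle first (step 4), seven-membered ring second (step 10).

Key step: step 4

Remark: the locants C1–C10 defined above are used for all intermediates; the Grignard reagent from 9 and the mixed anhydride from 20 are made in the flask and are not counted as steps.

Step 1
Reactants: 1 methyl 3-methylfuran-2-carboxylate
Product: 2 methyl 5-bromo-3-methylfuran-2-carboxylate
Conditions: Br2 (1.05 equiv), ClCH2CH2Cl, 60 °C
Reagents that add atoms: bromine, BrBr
Why: Electrophilic aromatic bromination of the furoate should occur at the only free α-position (C5 of the furan), the ester deactivating the ring enough to stop at monobromination; no stereocentre is formed.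

Step 2
Reactants: 2 methyl 5-bromo-3-methylfuran-2-carboxylate; 3 isopropylzinc bromide
Product: 4 methyl 3-methyl-5-(propan-2-yl)furan-2-carboxylate
Conditions: 3 (1.5 equiv), Pd(OAc)2 (2 mol%), 2-dicyclohexylphosphino-2',6'-bis(dimethylamino)biphenyl (4 mol%), THF–toluene, 20 °C
Reagents that add atoms: isopropylzinc bromide 3, CC(C)[Zn]Br
Why: Negishi cross-coupling of the heteroaryl bromide with a secondary alkylzinc halide, the bulky biaryl phosphine making reductive elimination faster than β-hydride elimination so that the isopropyl group should be transferred without isomerisation to n-propyl.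

Step 3
Reactants: 4 methyl 3-methyl-5-(propan-2-yl)furan-2-carboxylate
Product: 5 [3-methyl-5-(propan-2-yl)furan-2-yl]methanol
Conditions: LiAlH4, Et2O, 0 °C; aqueous NaOH work-up
Reagents that add atoms: none
Why: Hydride reduction of the ester (LiAlH4 ester reduction) should give the primary furylcarbinol, and the basic work-up avoids acid-induced furfuryl cation chemistry.

Step 4
Reactants: 5 [3-methyl-5-(propan-2-yl)furan-2-yl]methanol
Product: 8 (4R)-4-hydroxy-2-methyl-4-(propan-2-yl)cyclopent-2-en-1-one, via dihydrofuranol hemiketal 6 (not isolated), via ring-opened dienol ketone 7 (not isolated)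
Conditions: (R)-3,3'-bis(2,4,6-triisopropylphenyl)-1,1'-binaphthyl-2,2'-diyl N-(trifluoromethylsulfonyl)phosphoramide (10 mol%), H2O (10 equiv), ClCH2CH2Cl (0.02 M), 50 °C
Reagents that add atoms: water, O
Why: Proposed new method: the strong chiral Brønsted acid ionises the primary furylcarbinol of 5 to the furfuryl/oxocarbenium cation, water adds at the isopropyl-bearing furan carbon to give hemiketal 6, 6 opens to the (Z)-dienol ketone 7, and O-protonation of 7 gives a 1,4-dihydroxypentadienyl cation that closes by thermal conrotatory 4π electrocyclisation between the former CH2OH carbon (C3) and the former furan C5 (C4), after which enol–keto tautomerisation should deliver 8. The closest known reactions are the oxa-Piancatelli rearrangement of 5-alkylfurfuryl alcohols to racemic 4-alkyl-4-hydroxycyclopentenones and the chiral phosphoric acid or N-triflylphosphoramide catalysed aza-Piancatelli rearrangement, in which the same electrocyclisation is made enantioselective by the chiral counter-anion; new here is the enantioselective version with water as nucleophile and a primary carbinol. The only ring closed is the five-membered carbocycle, by a Nazarov-type conrotatory 4π closure of the pentadienyl cation (formally 5-endo), the furan ring being opened in the same operation. The single new stereocentre C4 is set by the torquoselectivity of that conrotation, controlled by the chiral phosphoramide anion hydrogen-bonded to both hydroxyl groups of the cation; the R configuration is required, and the antipodal acid would serve if the sense of induction is the reverse. The step needs water to attack the ring carbon and not another furan, which the blocked and electron-rich 5-position, the excess of water and the dilution should secure, while water attack at the exocyclic carbon only regenerates 5.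

Step 5
Reactants: 8 (4R)-4-hydroxy-2-methyl-4-(propan-2-yl)cyclopent-2-en-1-one; 9 (chloromethyl)dimethyl(propan-2-yloxy)silane (as its Grignard reagent)
Product: 11 (3aR,6aR)-2,2,4-trimethyl-6a-(propan-2-yl)-5-[(trimethylsilyl)oxy]-3,3a,6,6a-tetrahydro-2H-cyclopenta[d][1,2]oxasilole (cis-fused siloxane with tetrasubstituted enol silane C1=C2), via chloromagnesium enolate 10 (not isolated)
Conditions: t-BuMgCl (1.05 equiv), THF, −78 °C; then ClMgCH2SiMe2(OiPr) (from 9, Mg, THF; 2 equiv), −78 → 20 °C; then Me3SiCl, Et3N, DMPU, −78 → 0 °C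
Reagents that add atoms: Grignard reagent from (chloromethyl)dimethyl(propan-2-yloxy)silane 9, CC(C)O[Si](C)(C)CCl; chlorotrimethylsilane, C[Si](C)(C)Cl
Why: Alkoxide-directed (ligand-assisted) conjugate addition of a Grignard reagent to a 4-hydroxycyclopentenone: the magnesium alkoxide at C4 binds the hydroxymethyl-anion-equivalent Grignard reagent and should deliver it to C5 on its own face, so C6 arrives cis to the C4 oxygen (C5 set), the cis relationship is then locked by displacement of isopropoxide at silicon to give the five-membered siloxane, and silylation of the regiodefined enolate 10 stores it as the tetrasubstituted enol ether without equilibration toward C3.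

Step 6
Reactants: 11 cis-fused siloxane enol silane; 12 (2E)-but-2-enal
Product: 14 (3aR,4S,6aR)-4-[(1R,2E)-1-hydroxybut-2-en-1-yl]-2,2,4-trimethyl-6a-(propan-2-yl)hexahydro-2H-cyclopenta[d][1,2]oxasilol-5-one, via O-trimethylsilyl aldol adduct 13 (not isolated)
Conditions: 12 (1.5 equiv), Sc(OTf)3 (10 mol%), CH2Cl2, −78 °C; then aqueous citric acid, THF, 0 °C
Reagents that add atoms: (2E)-but-2-enal 12, C/C=C/C=O
Why: Mukaiyama aldol addition of the tetrasubstituted enol silane to the aldehyde carbonyl (1,2-addition, as is usual for β-substituted enals): the aldehyde should approach C1 from the convex face opposite the siloxane ring and the C5–C6 bond, so the new C1–C10 bond is trans to C5–C6 (quaternary C1 set, methyl on the face of C6), and in the open antiperiplanar transition state the propenyl group lies next to the small C1 methyl and away from the substituted ring carbon C5, which should give the 10R carbinol.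

Step 7
Reactants: 14 siloxane aldol
Product: 15 (2S,3S,4R)-4-hydroxy-2-[(1R,2E)-1-hydroxybut-2-en-1-yl]-3-(hydroxymethyl)-2-methyl-4-(propan-2-yl)cyclopentan-1-one
Conditions: H2O2 (30% aq.), KF, KHCO3, THF–MeOH, 20 °C
Reagents that add atoms: hydrogen peroxide, OO
Why: Tamao–Fleming oxidation of the alkoxysilane: fluoride-activated peroxide should replace the C6–Si bond by C6–OH and the Si–O bond to C4 is hydrolysed, so both hydroxyls are released without touching any stereocentre.

Step 8
Reactants: 15 triol ketone
Product: 16 (1R,2S,5R)-5-hydroxy-2-[(1R,2E)-1-hydroxybut-2-en-1-yl]-2-methyl-3-oxo-5-(propan-2-yl)cyclopentane-1-carbaldehyde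
Conditions: TEMPO (10 mol%), PhI(OAc)2 (1.1 equiv), CH2Cl2, 20 °C
Reagents that add atoms: none
Why: Nitroxyl-catalysed oxidation with PhI(OAc)2 is selective for the primary alcohol over the hindered secondary allylic and the tertiary alcohol and is mild enough that the aldehyde α-stereocentre C5 should not epimerise.

Step 9
Reactants: 16 aldehyde; 17 4,4,5,5-tetramethyl-2-(2-methylprop-2-en-1-yl)-1,3,2-dioxaborolane
Product: 18 (2S,3S,4R)-4-hydroxy-2-[(1R,2E)-1-hydroxybut-2-en-1-yl]-3-[(1S)-1-hydroxy-3-methylbut-3-en-1-yl]-2-methyl-4-(propan-2-yl)cyclopentan-1-one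
Conditions: 17 (1.5 equiv), (S)-3,3'-bis(2,4,6-triisopropylphenyl)-1,1'-binaphthyl-2,2'-diyl hydrogen phosphate (5 mol%), 4 Å molecular sieves, toluene, −30 °C
Reagents that add atoms: 2-methylallylboronic acid pinacol ester 17, CC(=C)CB1OC(C)(C)C(C)(C)O1
Why: Chiral phosphoric acid-catalysed allylboration of the aldehyde through a closed six-membered transition state tolerates the free hydroxyls and the ketone, and the (S)-acid, which directs allyl transfer to the Si face of aldehydes, should set C6 as S under catalyst control.

Step 10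
Reactants: 18 diene triol ketone
Product: 19 (1R,3aS,4R,8S,8aS)-1,4,8-trihydroxy-3a,6-dimethyl-1-(propan-2-yl)-1,2,4,7,8,8a-hexahydroazulen-3(3aH)-one
Conditions: second-generation Grubbs catalyst RuCl2(=CHPh)(PCy3)(H2IMes) (5 mol%), CH2Cl2 (0.005 M), 40 °C
Reagents that add atoms: none
Why: Ring-closing olefin metathesis between the 1,1-disubstituted alkene and the propenyl group (the catalyst loads on the propenyl group and propene is lost) should form the trisubstituted C8=C9 bond of the trans-fused seven-membered ring, a favourable closure with both chains held trans on adjacent ring carbons; no stereocentre changes.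

Step 11
Reactants: 19 bicyclic triol ketone; 20 (2Z)-2-methylbut-2-enoic acid (angelic acid)
Product: 21 (1R,3aS,4R,8S,8aS)-1-hydroxy-3a,6-dimethyl-3-oxo-1-(propan-2-yl)-1,2,3,3a,4,7,8,8a-octahydroazulene-4,8-diyl bis[(2Z)-2-methylbut-2-enoate]
Conditions: 20 (4 equiv), 2,4,6-trichlorobenzoyl chloride, Et3N, toluene, 20 °C; then 19, toluene, 80 °C
Reagents that add atoms: angelic acid 20, C/C=C(/C)C(=O)O
Why: Yamaguchi-type esterification through the mixed 2,4,6-trichlorobenzoic anhydride should acylate both secondary alcohols (C6 and C10) while the tertiary C4 hydroxyl stays free, and the absence of a nucleophilic amine catalyst during acyl transfer avoids Z-to-E isomerisation of the angelate.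

Step 12
Reactants: 21 bis-angelate ketone
Product: 22 (1R,3R,3aR,4R,8S,8aS)-1,3-dihydroxy-3a,6-dimethyl-1-(propan-2-yl)-1,2,3,3a,4,7,8,8a-octahydroazulene-4,8-diyl bis[(2Z)-2-methylbut-2-enoate]
Conditions: NaBH4, MeOH–THF, −40 °C; AcOH quench
Reagents that add atoms: none
Why: Borohydride reduction of the cyclopentanone should take place from the β face, anti to the angular C1 methyl that shields the α face (as in the reduction of 17-oxo steroids), giving the 2R alcohol cis to the methyl and to the C4 hydroxyl, while the low temperature leaves the two conjugated esters untouched.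

**Compound list**
1 | methyl 3-methylfuran-2-carboxylate | COC(=O)c1occc1C | starting material
2 | methyl 5-bromo-3-methylfuran-2-carboxylate | COC(=O)c1oc(Br)cc1C | intermediate
3 | isopropylzinc bromide | CC(C)[Zn]Br | starting material
4 | methyl 3-methyl-5-(propan-2-yl)furan-2-carboxylate | COC(=O)c1oc(C(C)C)cc1C | intermediate
5 | [3-methyl-5-(propan-2-yl)furan-2-yl]methanol | OCc1oc(C(C)C)cc1C | intermediate
6 | 4-methyl-5-methylidene-2-(propan-2-yl)-2,5-dihydrofuran-2-ol (hemiketal) | C=C1OC(O)(C(C)C)C=C1C | intermediate (not isolated)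
7 | (3Z)-2-hydroxy-3,6-dimethylhepta-1,3-dien-5-one | C=C(O)/C(C)=C\C(=O)C(C)C | intermediate (not isolated)
8 | (4R)-4-hydroxy-2-methyl-4-(propan-2-yl)cyclopent-2-en-1-one | O=C1C[C@@](O)(C(C)C)C=C1C | intermediate
9 | (chloromethyl)dimethyl(propan-2-yloxy)silane | CC(C)O[Si](C)(C)CCl | starting material
10 | chloromagnesium enolate of the cis-fused siloxane ketone (C1=C2 enolate, C4–O–Si–C6 ring closed) | CC1=C(O[Mg]Cl)C[C@@](O2)(C(C)C)[C@@H]1C[Si]2(C)C | intermediate (not isolated)
11 | (3aR,6aR)-2,2,4-trimethyl-6a-(propan-2-yl)-5-[(trimethylsilyl)oxy]-3,3a,6,6a-tetrahydro-2H-cyclopenta[d][1,2]oxasilole | CC1=C(O[Si](C)(C)C)C[C@@](O2)(C(C)C)[C@@H]1C[Si]2(C)C | intermediate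
12 | (2E)-but-2-enal | C/C=C/C=O | starting material
13 | O-trimethylsilyl ether of aldol 14 | C/C=C/[C@@H](O[Si](C)(C)C)[C@@]1(C)C(=O)C[C@@](O2)(C(C)C)[C@@H]1C[Si]2(C)C | intermediate (not isolated)
14 | (3aR,4S,6aR)-4-[(1R,2E)-1-hydroxybut-2-en-1-yl]-2,2,4-trimethyl-6a-(propan-2-yl)hexahydro-2H-cyclopenta[d][1,2]oxasilol-5-one | C/C=C/[C@@H](O)[C@@]1(C)C(=O)C[C@@](O2)(C(C)C)[C@@H]1C[Si]2(C)C | intermediate
15 | (2S,3S,4R)-4-hydroxy-2-[(1R,2E)-1-hydroxybut-2-en-1-yl]-3-(hydroxymethyl)-2-methyl-4-(propan-2-yl)cyclopentan-1-one | C/C=C/[C@@H](O)[C@@]1(C)C(=O)C[C@@](O)(C(C)C)[C@@H]1CO | intermediate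
16 | (1R,2S,5R)-5-hydroxy-2-[(1R,2E)-1-hydroxybut-2-en-1-yl]-2-methyl-3-oxo-5-(propan-2-yl)cyclopentane-1-carbaldehyde | C/C=C/[C@@H](O)[C@@]1(C)C(=O)C[C@@](O)(C(C)C)[C@@H]1C=O | intermediate
17 | 4,4,5,5-tetramethyl-2-(2-methylprop-2-en-1-yl)-1,3,2-dioxaborolane | CC(=C)CB1OC(C)(C)C(C)(C)O1 | starting material
18 | (2S,3S,4R)-4-hydroxy-2-[(1R,2E)-1-hydroxybut-2-en-1-yl]-3-[(1S)-1-hydroxy-3-methylbut-3-en-1-yl]-2-methyl-4-(propan-2-yl)cyclopentan-1-one | C/C=C/[C@@H](O)[C@@]1(C)C(=O)C[C@@](O)(C(C)C)[C@@H]1[C@@H](O)CC(C)=C | intermediate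
19 | (1R,3aS,4R,8S,8aS)-1,4,8-trihydroxy-3a,6-dimethyl-1-(propan-2-yl)-1,2,4,7,8,8a-hexahydroazulen-3(3aH)-one | O[C@H]1CC(C)=C[C@@H](O)[C@@]2(C)C(=O)C[C@@](O)(C(C)C)[C@H]12 | intermediate
20 | (2Z)-2-methylbut-2-enoic acid (angelic acid) | C/C=C(/C)C(=O)O | starting material
21 | (1R,3aS,4R,8S,8aS)-1-hydroxy-3a,6-dimethyl-3-oxo-1-(propan-2-yl)-1,2,3,3a,4,7,8,8a-octahydroazulene-4,8-diyl bis[(2Z)-2-methylbut-2-enoate] | C/C=C(/C)C(=O)O[C@H]1CC(C)=C[C@@H](OC(=O)/C(C)=C\C)[C@@]2(C)C(=O)C[C@@](O)(C(C)C)[C@H]12 | intermediate
22 | (1R,3R,3aR,4R,8S,8aS)-1,3-dihydroxy-3a,6-dimethyl-1-(propan-2-yl)-1,2,3,3a,4,7,8,8a-octahydroazulene-4,8-diyl bis[(2Z)-2-methylbut-2-enoate] | C/C=C(/C)C(=O)O[C@H]1CC(C)=C[C@@H](OC(=O)/C(C)=C\C)[C@@]2(C)[C@H](O)C[C@@](O)(C(C)C)[C@H]12 | target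

Total step count: 12. Longest linear sequence: 12 steps (1 → 22); all other components are commercial.

**Steps most likely to fail**

Step 4 (Proposed new method). The chiral anion may give insufficient enantio-induction in the presence of water, or ionisation of the primary carbinol may be slow enough that furan oligomerisation competes. The fallback sets out from 5 and uses known chemistry only. Racemic oxa-Piancatelli rearrangement under achiral conditions (ZnCl2, acetone–H2O, reflux) should give racemic 4-hydroxy-2-methyl-4-(propan-2-yl)cyclopent-2-en-1-one F1. Corey–Bakshi–Shibata reduction of F1 with (S)-2-methyl-CBS-oxazaborolidine ((S)-1-methyl-3,3-diphenyltetrahydro-1H,3H-pyrrolo[1,2-c][1,3,2]oxazaborole) and BH3·SMe2 in THF at −20 °C reduces both enantiomers under reagent control. This should give the separable diastereomers cis-(1R,4R)-2-methyl-4-(propan-2-yl)cyclopent-2-ene-1,4-diol F2 and trans-(1R,4S)-2-methyl-4-(propan-2-yl)cyclopent-2-ene-1,4-diol F3. After chromatography, MnO2 in CH2Cl2 oxidises the allylic alcohol of F2, and the route is rejoined at 8.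

Step 6. Competition between open transition states may give poor control of the C10 configuration, and conjugate addition to the enal may compete with carbonyl addition. The fallback sets out from 11 and fixes C10 by reduction instead of by C–C bond formation. MeLi in THF at 0 °C cleaves the enol silane to the lithium enolate of the siloxane ketone F4. C-Acylation of F4 with 1-[(2E)-but-2-enoyl]-1H-benzotriazole at −78 °C should give the 1,3-diketone (3aR,4R,6aR)-4-[(2E)-but-2-enoyl]-2,2,4-trimethyl-6a-(propan-2-yl)hexahydro-2H-cyclopenta[d][1,2]oxasilol-5-one F5, in which C10 is not yet a stereocentre. Luche reduction (NaBH4, CeCl3·7H2O, MeOH, −78 °C) should then reduce the conjugated carbonyl selectively, with hydride adding to the cerium-chelated diketone from the face anti to C5. The route is rejoined at 14.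

Step 5. Facial control by the magnesium alkoxide may be lost, or the Grignard reagent may add to the carbonyl group. The fallback sets out from 8 and replaces intermolecular delivery by a covalent tether. Silylation of the tertiary alcohol with (bromomethyl)chlorodimethylsilane and imidazole in CH2Cl2 should give (4R)-4-{[(bromomethyl)dimethylsilyl]oxy}-2-methyl-4-(propan-2-yl)cyclopent-2-en-1-one F6. Silicon-tethered 5-exo radical cyclisation (Bu3SnH, AIBN, benzene, 80 °C, slow addition) forms the C5–C6 bond necessarily cis to the C4 oxygen and should give (3aR,6aR)-2,2,4-trimethyl-6a-(propan-2-yl)hexahydro-2H-cyclopenta[d][1,2]oxasilol-5-one F7 as a mixture of C1 epimers. Thermodynamic enol silylation of F7 (Me3SiI, (Me3Si)2NH, CH2Cl2, −20 → 20 °C) should give the more substituted enol ether, and the route is rejoined at 11.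

**Further compounds**
F1 | step 4 | racemic 4-hydroxy-2-methyl-4-(propan-2-yl)cyclopent-2-en-1-one | O=C1CC(O)(C(C)C)C=C1C
F2 | step 4 | cis-(1R,4R)-2-methyl-4-(propan-2-yl)cyclopent-2-ene-1,4-diol | O[C@@H]1C[C@@](O)(C(C)C)C=C1C
F3 | step 4 | trans-(1R,4S)-2-methyl-4-(propan-2-yl)cyclopent-2-ene-1,4-diol | O[C@@H]1C[C@](O)(C(C)C)C=C1C
F4 | step 6 | lithium enolate of the siloxane ketone | CC1=C(O[Li])C[C@@](O2)(C(C)C)[C@@H]1C[Si]2(C)C
F5 | step 6 | (3aR,4R,6aR)-4-[(2E)-but-2-enoyl]-2,2,4-trimethyl-6a-(propan-2-yl)hexahydro-2H-cyclopenta[d][1,2]oxasilol-5-one | C/C=C/C(=O)[C@@]1(C)C(=O)C[C@@](O2)(C(C)C)[C@@H]1C[Si]2(C)C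
F6 | step 5 | (4R)-4-{[(bromomethyl)dimethylsilyl]oxy}-2-methyl-4-(propan-2-yl)cyclopent-2-en-1-one | O=C1C[C@@](O[Si](C)(C)CBr)(C(C)C)C=C1C
F7 | step 5 | (3aR,6aR)-2,2,4-trimethyl-6a-(propan-2-yl)hexahydro-2H-cyclopenta[d][1,2]oxasilol-5-one (C1 epimers) | CC1C(=O)C[C@@](O2)(C(C)C)[C@@H]1C[Si]2(C)C
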